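Saturday's and Thursday's flasks repeat Wednesday's with more free base, so you have a series in one setting, and the question is how much that setting matters.

| flask | electrophile | free base | protonated nucleophile | time |
|---|---|---|---|---|
| Wednesday's | 5.0 × 10⁻⁴ M | 1.50 equiv | 0.800 equiv | 8.0 s |
| Saturday's | 5.0 × 10⁻⁴ M | 2.20 equiv | 0.800 equiv | 8.0 s |
| Thursday's | 5.0 × 10⁻⁴ M | 3.40 equiv | 0.800 equiv | 8.0 s |

    electrophile + nucleophile → acid set free + product (k1 = 33500 M⁻¹ s⁻¹)
    nucleophile + acid set free ⇌ protonated nucleophile, settled at all times (K2 = 3.36 × 10⁶ M⁻¹)
    acid set free + free base ⇌ salt of the base, settled at all times (K3 = 1.0 × 10⁷ M⁻¹)
    2 electrophile → homo dimer (k4 = 221 M⁻¹ s⁻¹)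
    acid set free → by-product carried off (k5 = 3.66 s⁻¹)

- in percentages every species weighs as the electrophile in it: one homo dimer counts as two
- where a step has two of a species, its rate is k times that concentration squared, and two are used at each turn
- run time (Wednesday's): 8.0 s

* part of the electrophile that has reacted at the end, Wednesday's
* part of the electrophile that has reacted at the end, Saturday's
* part of the electrophile that has reacted at the end, Thursday's
* what raising the equivalents of free base from its lowest to its highest value here does to the part of the electrophile that has reacted (changes below 5 percentage points count as none) (it rises / no change / it falls)

Start with the balance of the protonated nucleophile, the limiting reagent. Each product takes one, so 0.800 equiv of it can make that much product and no more, which leaves a surplus of 1.00 × 10⁻⁴ M of electrophile. On Wednesday's charge, coupling halves the nucleophile in 0.041 s, far less than the run, so I treat it as finished at once. The surplus then goes by the dimer step, with a first half-life of 22.6 s, longer than the run. Being second order, it falls by the factor one plus run time over that half-life. Call the reach 85.2% the part reacted once the limiting charge has become product and the surplus has dimerised for the run.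

But you should object that coupling needs free base. Each product sets two acid free, one from the protonated nucleophile and one by coupling, so the charge calls for 1.60 equivalents of base. Wednesday's flask has less, while Saturday's and Thursday's have more. Wednesday's could therefore stall at 0.750 equivalents of product unless acid is carried off, and the same reckoning then gives 82.7%. That is 2.6 percentage points below the reach, inside the margin, so I commit to no change. One doubt stays: the dimer step also runs during coupling, so my figures should sit a little low.

The forecast says 87.5% (84% to 91%) for Wednesday's, 86% (83% to 89%) for Saturday's and 85.5% (82.5% to 88.5%) for Thursday's, and no change, holding of Wednesday's that “loss of the acid lets it finish nearly as far”. It puts Wednesday's above the other two, where my stalled figure for Wednesday's stands below my reach for the other two.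

Wednesday's, Saturday's and Thursday's flasks give 87.0%, 86.4% and 86.2%, a change of 0.77 points, which counts as no change. Wednesday's stands above the other two and above my reach. Now take Saturday's with 0.480 equiv of protonated nucleophile, where the base needed is below the charge. The reach becomes 72.9%. That flask ends at 73.3% reacted, with product at 48.0% and 27% of the electrophile still there.

The constants used here are made up; no experiment stands behind them.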